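The minute is my unit here: I turn each constant into a time at the charged amounts and lay those times beside the time allowed.

    Q + J → Q.J, rate k1*[Q]^2*[J]^0.5 (k1 = 4.3 M⁻¹·⁵ s⁻¹, Ea1 = 36.0 kJ mol⁻¹)
    Q + Q.J → Q.Q.J (k2 = 1.0 M⁻¹ s⁻¹, Ea2 = 46.0 kJ mol⁻¹)
    J ⇌ Z (K3 = 1.1, k3 = 0.0052 s⁻¹, Ea3 = 77.0 kJ mol⁻¹, ΔH3 = 15.0 kJ mol⁻¹)
    J + Q.J → J.Q.J (k4 = 0.15 M⁻¹ s⁻¹, Ea4 = 46.0 kJ mol⁻¹)
    (constants at 25 °C)

common to all: Q 10 mM; J 18.0 mM; time 4.0 min
- Monday's: temperature −35 °C
- Saturday's: temperature −15 °C
- Wednesday's: temperature 25 °C
- Friday's: temperature 5 °C

- which flask leads in amount of Q.J, in percent of the Q charged ("all alike" within 1.5 percentage points) (Monday's / Saturday's / Wednesday's / Friday's / all alike)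
- how much Q.J is there at the end, in percent of the Q charged: Monday's
- how much Q.J is there at the end, in percent of the Q charged: Saturday's
- how much Q.J is there at the end, in percent of the Q charged: Wednesday's
- how much Q.J is there at the end, in percent of the Q charged: Friday's

- a species is counted by the Q in it: one Q.Q.J counts as two
- at 25 °C the constants are as listed, elsewhere as the activation energies and enthalpies make them

Let q be the fraction of the charged Q still free. In Wednesday's, my fill time is the charge of Q over the rate of Q + J at charged amounts, that is one over the rate constant, the charged Q and the root of the charged J: 2.89 min. Q.J is spent with Q and with J, and its pseudo-first-order life, my spend time, is 1.31 min; the reaction with Q is the faster drain. With Q and J held at their charges, spend time over fill time is the fraction of the charge at which Q.J is made as fast as it is spent: the ceiling. Wednesday's stands at 45.4%.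

In Friday's the times stretch to 8.21 min and 4.98 min, the spend time further, so Friday's ceiling is 60.7%. With Q and J still held at their charges, Q.J climbs toward its ceiling by one minus the exponential of minus time over spend time. That gives 33.5% for Friday's and 43.3% for Wednesday's.

I distrust this, because Wednesday's time allowed outlasts its fill time, so holding Q at its charge is unsafe there. That is the weak link. Making goes as q squared, so with J held and the use of Q by Q.J left aside, I estimate q at one over one plus time over fill time: 0.672 in Friday's, 0.419 in Wednesday's. Spending goes roughly as q, so the ceiling shrinks by q, and the climb slows by the mean of one and q. Now Friday's gives 20.0% and Wednesday's 16.9%. Saturday's, with times of 27.4 min and 23.3 min and q of 0.873, gives 11.0%. Monday's, with 112 min and 141 min and q of 0.966, gives 3.34%. I commit to Friday's leading.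

The forecast, holding that “the cold flasks barely form it in 4 minutes”, gives 3.4% for Monday's, 11.7% for Saturday's, 15.9% for Wednesday's and 20.8% for Friday's, and names Friday's.

The simulation gives 3.38% for Monday's, 11.5% for Saturday's, 15.8% for Wednesday's and 20.9% for Friday's, so Friday's leads.

Wednesday's is held down by the reaction of Q with Q.J, the largest single effect: a run without it ends at 41.2% instead of 15.8%. Friday's ceiling, moved to the end amounts of Q and J, is 32.1%, above its Q.J, and the run has Q.J made 1.54 times faster than used up at 4.00 min, each step taken net.

Take Friday's with 4.5 mM of J: the fill time becomes twice as long, the ceiling 36.1%, q 0.804, and the same climb gives 13.2%. The simulated flask ends at 12.3%.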